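## Structural features

Halimane numbering is used throughout. The target is a halimane-type diterpenoid ester. Ring A (C1–C5, C10) is a cyclohexenone with the C2 ketone conjugated to the C1=C10 alkene. Ring B (C5–C10) is a saturated cyclohexane fused to it through C5–C10, and C9 carries a 3-methyl-5-hydroxypentyl chain (C11–C15, methyl on C13).

There are five stereocentres: quaternary C4 (methyl and methyl ester), the ring-fusion methine C5 next to it, the methine C8 (methyl), the adjacent quaternary C9 (methyl and chain), and the remote C13. H5 and the C4 ester lie on one face of the bicycle; the methyls on C4, C8 and C9 lie on the other.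

C4/C5 and C8/C9 are two vicinal pairs, each with a quaternary carbon. Both C5 and C9 are bonded to sp2 C10, so neither can be introduced by conjugate chemistry of the finished enone.

The fragile points are the enone (its γ-hydrogen at C5 allows base-mediated dienolisation and loss of the ring-fusion configuration), the primary alcohol, and the methyl ester, which is hindered but must survive every reduction.

The real difficulty is the C8/C9 pair: a quaternary carbon with two different alkyl groups next to a methine, the two methyls cis, in a ring with no neighbouring function to direct them. C13 is too far from the rings to be controlled by them and must come from the chiral pool.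

The key step uses exactly this vicinal arrangement. C9 becomes the carbon end of a lactone enolate conjugated with C1=C10, C8 becomes the end of an E-propenyl group on C6, and a temporary O–C6 bond holds them in a δ-lactone fused to ring A. A [3,3] shift then forms C8–C9, closes ring B and sets both centres from the single carbinol centre C6.

## Logic of the disconnections

**32 ⇒ 31 ⇒ 30.** No skeletal bond is cut; the O–Si bond at C15 and the C2 carbonyl oxygen are removed. The hydroxyl must be masked through all enolate chemistry, and C2 is the only allylic methylene of the C1=C10 alkene. The gain is that the base-sensitive enone is absent from every earlier compound. The demand is an allylic oxidation of 30 that takes a C2 hydrogen and not the tertiary C5 hydrogen, and a final desilylation that does not enolise 31.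

**30 ⇒ 28 ⇒ 26 ⇒ 25.** The C9 methyl is traced to a carboxyl carbon and the C6–C7 single bond to an alkene. These are the two functions a [3,3] shift leaves behind. The demand is a carboxyl-to-methyl conversion that spares the C4 ester and never places a radical on the carbon attached to C9, because that radical would add to the neighbouring C1=C10 alkene. The hydrogenation must tell C6=C7 from C1=C10 and must come before any strong base, since C5–H in 25 is doubly allylic.

**25 ⇒ 22.** The C8–C9 bond is cut and the O–C6 bond is reconnected. C8 and C9 are vicinal, C9 can be an enolate carbon, and C8 can be an alkene terminus. Ring B and two stereocentres are exchanged for a δ-lactone with one carbinol centre and an E alkene. The forward step needs enolisation at C9 only, O-silylation to 23, and a thermal shift through a boat that the ring enforces.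

**22 ⇒ 15 + 20.** The C9–C11 bond is cut. C9 in 15 is both α to the lactone carbonyl and allylic, so it is the natural nucleophile, and the chain arrives whole with C13 already set. The demand is α- and not γ-alkylation of 21. The configuration formed at C9 is of no consequence because it is erased in 23.

**15 ⇒ 12 ⇒ 9 + 10.** The lactone acyl–O6 bond and the C9–C10 bond are cut. An sp2–sp3 coupling at an enol triflate fixes the alkene as C1=C10 without ambiguity. This leads back to a monocyclic ketone and a two-carbon ester. The forward steps need kinetic enolisation toward C1 (via 8), coupling of 11 at a hindered vinyl triflate, and a ring closure (via 13 and 14) that neither ionises the allylic C6–O bond nor lets O6 attack the C4 ester.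

**9 ⇒ 7 ⇒ 6 ⇒ 3 + 4.** The C5–C6 bond and the C4–CH3 bond are cut. Conjugate addition creates the C5 enolate 5 regiospecifically, and an aldehyde is the best trap for it. Three contiguous stereocentres are taken back to an achiral enone and an achiral enal. The demand is catalyst control at C4, attack at C5 anti to the C4 ester, and a closed transition state for the anti relation at C6.

**3 ⇒ 2 ⇒ 1.** The bond between C4 and the ester carbon is cut. A vinylogous acyl triflate of a symmetrical diketone is carbonylated, which reaches a bulk chemical in two steps. The demand is that palladium insertion outruns addition of methanol to 2.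

**20 ⇒ 19 ⇒ 18 ⇒ 17 ⇒ 16.** No carbon–carbon bond is cut; the two ends of the five-carbon chain are told apart. The acid carbon of 16 must become C11 and the ester carbon C15, otherwise C13 would have the wrong configuration. The demand is two chemoselective reductions (acid before ester, ester beside iodide).

## Other disconnections considered

**Alternative 1: intramolecular Heck closure of ring B at C9.** The cut is C9–C10. In the forward step zerovalent palladium (from Pd(OAc)2 and BINAP) would insert into the C10–O bond of enol triflate A2. The vinylpalladium would add 6-exo across the trisubstituted C9=C11 alkene, and β-hydride elimination toward C12 would give diene A1.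

- In its favour: quaternary C9 is made with its methyl already in place, so the carboxyl-to-methyl conversion of the chosen plan disappears. On step economy after the key step this alternative is the better one. β-Hydride elimination can only go toward C12 because C9 has no hydrogen, and the C1=C10 alkene is delivered in place, which is equal to the chosen plan.
- Against it: C9 has to be set relative to C8 by facial selection on a trisubstituted alkene in a flexible tether. The ligand and the two existing centres may be matched or mismatched, and nothing in the mechanism ties C9 to C8 as the boat does in the chosen plan. Re-addition of palladium hydride could move the C11=C12 alkene toward C13 and erase that centre. A2 also needs a chain with an E-trisubstituted alkene between two stereocentres, and that chain must first be attached at C5.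
- Comparison: the mechanism is catalyst-controlled against chirality transfer; the endgame is shorter, the fragment synthesis longer, and stereochemical security at C8/C9 is lower.

**Alternative 2: malonate-lactone Claisen ring contraction that builds ring A.** The cut is C4–C5, with O–C1 reconnected. Soft enolisation of δ-lactone malonate A4 (Me3SiOTf, Et3N) would give the endocyclic silyl ketene acetal, and its [3,3] shift would give acid ester A3 with the C1=C10 alkene.

- In its favour: it is the same reaction family as the chosen key step, with the same ring-enforced boat, so the mechanistic footing is equal. The malonate acidity makes ketene acetal formation easier than with LiN(i-Pr)2, which is a point in its favour. The C2 oxygen is carried from the start, so the late allylic C–H oxidation and its regiochemical question are avoided, which is also better.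
- Against it: the step builds ring A on a finished ring B, so the C8/C9 pair, the hardest part of the molecule, must be solved first by other means. A3 is a malonic half ester: two geminal carboxyl groups on C4 must be told apart, one must be reduced to methyl next to the other, and decarboxylation on heating is a risk. A second orthogonal protecting group is needed for C15.
- Comparison: equal in mechanism, better in the C2 oxidation state, worse in what the key step achieves, and probably longer overall.

**Alternative 3: three-component conjugate methylation and alkylation on ring A.** The cuts are C4–CH3 and C5–C6. The first half is the same operation as step 3 of the chosen plan: Me3Al adds to 3 under Cu(O2CC4H3S) (monovalent copper) and a phosphoramidite. Enolate 5, activated with MeLi, would then be alkylated at C5 by iodide A6 to give ketone A5.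

- In its favour: it is convergent, and C4 and C5 are set in one flask exactly as in the chosen plan (equal). All of C6–C15 arrives at once with the C8 and C9 methyls as carbon, so no carboxyl-to-methyl conversion is needed (better).
- Against it: an aluminium enolate is a poor nucleophile toward an unactivated primary alkyl iodide even as an ate complex, whereas the aldehyde used in the chosen plan is a far better trap. Slow alkylation leaves time for proton transfer and for alkylation at C1. The facial question at C5 is the same as in the chosen plan (equal). The step neither closes ring B nor creates C9; that is left to the cyclisation of A2 (made from A5) to A1, with the weaknesses listed under Alternative 1. A6 is also a long fragment.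
- Comparison: better convergence on paper, but the main stereochemical problem is postponed and not solved.

Key step: step 13

Remark on the chemistry: the enantiomer of the phosphoramidite ligand (written L*, from biphenyl-2,2'-diol and a bis(1-arylethyl)amine) is taken to be the one that places methyl on the face of 3 giving (S) at C4; this sense is checked on the protonated adduct before the aldol is run.

Remark on the chemistry: 22 is drawn as its 9R epimer; the 9S epimer or a mixture is equally usable because C9 becomes trigonal in 23.

## Steps

Step 1
Reactants: 1 cyclohexane-1,3-dione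
Product: 2 3-oxocyclohex-1-en-1-yl trifluoromethanesulfonate
Conditions: Tf2O, pyridine, CH2Cl2, −78 to 0 °C
Reagents that add atoms: trifluoromethanesulfonic anhydride, O=S(=O)(OS(=O)(=O)C(F)(F)F)C(F)(F)F
Why: O-sulfonylation of the enol form of a symmetrical 1,3-diketone gives the vinylogous acyl triflate; only one regioisomer is possible.

Step 2
Reactants: 2 3-oxocyclohex-1-en-1-yl trifluoromethanesulfonate
Product: 3 methyl 3-oxocyclohex-1-ene-1-carboxylate
Conditions: CO (1 atm), MeOH, Pd(OAc)2 (cat.), PPh3, Et3N, DMF, 60 °C
Reagents that add atoms: carbon monoxide, [C-]#[O+]; methanol, CO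
Why: Palladium-catalysed alkoxycarbonylation of a vinyl triflate: zerovalent palladium formed in the flask inserts into the C–O bond, CO inserts and methanol cleaves the acylpalladium. Insertion into this electron-poor triflate is fast, which keeps addition–elimination of methanol at the β-carbon minor.

Step 3
Reactants: 3 methyl 3-oxocyclohex-1-ene-1-carboxylate; 4 (E)-but-2-enal
Product: 6 methyl (1S,2S)-2-[(1S,2E)-1-hydroxybut-2-en-1-yl]-1-methyl-3-oxocyclohexane-1-carboxylate, via dimethylaluminium enolate 5 (not isolated)
Conditions: Me3Al, Cu(O2CC4H3S) (5 mol %), phosphoramidite L* (10 mol %), Et2O, −30 °C; then 4, −78 to −40 °C; aq. potassium sodium tartrate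
Reagents that add atoms: trimethylaluminium, C[Al](C)C
Why: Copper-catalysed asymmetric conjugate addition of an aluminium methyl to a cyclohexenone with an acceptor on the β-carbon puts the methyl on C4 (β to the ketone) with the ligand fixing 4S, and leaves enolate 5 defined in position. The ring (E) enolate adds to the aldehyde carbonyl through a closed Zimmerman–Traxler chair, which gives the anti aldol (6S), on the face of C5 anti to the pseudoaxial methoxycarbonyl group of C4 (5S). Low temperature keeps retro-aldol and methyl transfer to the aldehyde minor.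

Step 4
Reactants: 6 methyl (1S,2S)-2-[(1S,2E)-1-hydroxybut-2-en-1-yl]-1-methyl-3-oxocyclohexane-1-carboxylate
Product: 7 methyl (1S,2S)-1-methyl-3-oxo-2-[(1S,2E)-1-(triethylsilyloxy)but-2-en-1-yl]cyclohexane-1-carboxylate
Conditions: Et3SiCl, imidazole, DMF, 0 °C
Reagents that add atoms: chlorotriethylsilane, CC[Si](Cl)(CC)CC
Why: Silylation of a secondary alcohol with imidazole as a mild base, which causes neither retro-aldol nor epimerisation at C5; the ether later prevents O-sulfonylation of the hydroxyl.

Step 5
Reactants: 7 methyl (1S,2S)-1-methyl-3-oxo-2-[(1S,2E)-1-(triethylsilyloxy)but-2-en-1-yl]cyclohexane-1-carboxylate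
Product: 9 methyl (1S,2S)-1-methyl-2-[(1S,2E)-1-(triethylsilyloxy)but-2-en-1-yl]-3-(trifluoromethanesulfonyloxy)cyclohex-3-ene-1-carboxylate, via potassium enolate 8 (not isolated)
Conditions: KN(SiMe3)2, THF, −78 °C; then PhNTf2, −78 to 0 °C
Reagents that add atoms: N-phenylbis(trifluoromethanesulfonimide), O=S(=O)(N(c1ccccc1)S(=O)(=O)C(F)(F)F)C(F)(F)F
Why: Kinetic deprotonation by the bulky amide takes a C1 hydrogen (methylene) and not the hindered tertiary C5 hydrogen beside quaternary C4, and the enolate is O-sulfonylated by the triflimide. This fixes the alkene as C1=C10 and locks the configuration of C5.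

Step 6
Reactants: 9 methyl (1S,2S)-1-methyl-2-[(1S,2E)-1-(triethylsilyloxy)but-2-en-1-yl]-3-(trifluoromethanesulfonyloxy)cyclohex-3-ene-1-carboxylate; 10 tert-butyl bromoacetate
Product: 12 methyl (1S,2S)-3-(2-tert-butoxy-2-oxoethyl)-1-methyl-2-[(1S,2E)-1-(triethylsilyloxy)but-2-en-1-yl]cyclohex-3-ene-1-carboxylate, via (2-tert-butoxy-2-oxoethyl)zinc bromide 11 (not isolated)
Conditions: 10, Zn (Me3SiCl-activated), THF, 40 °C; then 9, Pd2(dba)3 (cat.), XPhos, THF, 50 °C
Reagents that add atoms: none
Why: Negishi coupling of a Reformatsky reagent with an enol triflate: zerovalent palladium inserts into the C10–O bond, the zinc enolate transmetalates through carbon and reductive elimination forms C9–C10. The alkene position is fixed by the triflate, and the mild organozinc leaves both esters and the silyl ether untouched.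

Step 7
Reactants: 12 methyl (1S,2S)-3-(2-tert-butoxy-2-oxoethyl)-1-methyl-2-[(1S,2E)-1-(triethylsilyloxy)but-2-en-1-yl]cyclohex-3-ene-1-carboxylate
Product: 15 methyl (1S,8S,8aS)-8-methyl-3-oxo-1-[(E)-prop-1-en-1-yl]-3,4,6,7,8,8a-hexahydro-1H-isochromene-8-carboxylate, via trimethylsilyl ester 13 (not isolated), via hydroxy acid 14 (not isolated)
Conditions: Me3SiOTf, 2,6-lutidine, CH2Cl2, 0 °C; then HF·pyridine, THF, 0 °C to rt; then EDC·HCl, DMAP, CH2Cl2, rt
Reagents that add atoms: none
Why: The silyl triflate with a hindered base converts the tert-butyl ester into the silyl ester without free strong acid, so the allylic C6–O bond is not ionised; fluoride then removes both silyl groups. Carbodiimide activation of the only free carboxyl closes the six-membered lactone (6-exo-trig acyl substitution) in preference to attack of O6 on the unactivated, hindered C4 ester.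

Step 8
Reactants: 16 (R)-5-methoxy-3-methyl-5-oxopentanoic acid
Product: 17 methyl (R)-5-hydroxy-3-methylpentanoate
Conditions: BH3·SMe2, THF, 0 °C to rt; MeOH
Reagents that add atoms: none
Why: Borane reduces a carboxylic acid far faster than an ester (acyloxyborane pathway), so only the acid terminus, the future C11, becomes CH2OH; the stereocentre is not involved.

Step 9
Reactants: 17 methyl (R)-5-hydroxy-3-methylpentanoate
Product: 18 methyl (S)-5-iodo-3-methylpentanoate
Conditions: I2, PPh3, imidazole, CH2Cl2, 0 °C
Reagents that add atoms: iodine, II
Why: Appel-type iodination: the alkoxyphosphonium ion is displaced by iodide in an SN2 step at the primary carbon, fast enough at 0 °C that the δ-hydroxy ester does not lactonise. The descriptor changes only because iodine changes the CIP priorities.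

Step 10
Reactants: 18 methyl (S)-5-iodo-3-methylpentanoate
Product: 19 (S)-5-iodo-3-methylpentan-1-ol
Conditions: i-Bu2AlH, CH2Cl2, −78 to −20 °C; aq. potassium sodium tartrate
Reagents that add atoms: none
Why: Hydride reduction of the ester to the primary alcohol; the aluminium hydride does not reduce a primary alkyl iodide at low temperature, and the cold aluminium alkoxide does not cyclise onto it.

Step 11
Reactants: 19 (S)-5-iodo-3-methylpentan-1-ol
Product: 20 (S)-tert-butyl[(5-iodo-3-methylpentyl)oxy]dimethylsilane
Conditions: t-BuMe2SiCl, imidazole, CH2Cl2, 0 °C to rt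
Reagents that add atoms: tert-butylchlorodimethylsilane, CC(C)(C)[Si](C)(C)Cl
Why: Standard silylation of a primary alcohol; the weak base does not promote cyclisation of the iodo alcohol to a tetrahydropyran.

Step 12
Reactants: 15 methyl (1S,8S,8aS)-8-methyl-3-oxo-1-[(E)-prop-1-en-1-yl]-3,4,6,7,8,8a-hexahydro-1H-isochromene-8-carboxylate; 20 (S)-tert-butyl[(5-iodo-3-methylpentyl)oxy]dimethylsilane
Product: 22 methyl (1S,4R,8S,8aS)-4-[(3R)-5-(tert-butyldimethylsilyloxy)-3-methylpentyl]-8-methyl-3-oxo-1-[(E)-prop-1-en-1-yl]-3,4,6,7,8,8a-hexahydro-1H-isochromene-8-carboxylate, via lithium dienolate 21 (not isolated)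
Conditions: LiN(i-Pr)2, THF, −78 °C; then 20, DMPU, −78 to −30 °C
Reagents that add atoms: none
Why: The C9 hydrogens of 15 are α to the lactone carbonyl and allylic, so the amide base gives only dienolate 21 (the C4 ester has no α-hydrogen), and the primary iodide alkylates it at the α-carbon in an SN2 step, the usual kinetic site of an extended enolate. The new C9 centre is not relevant because it becomes trigonal in the next step, and the temperature is kept low so that 21 does not rearrange before it is alkylated.

Step 13
Reactants: 22 methyl (1S,4R,8S,8aS)-4-[(3R)-5-(tert-butyldimethylsilyloxy)-3-methylpentyl]-8-methyl-3-oxo-1-[(E)-prop-1-en-1-yl]-3,4,6,7,8,8a-hexahydro-1H-isochromene-8-carboxylate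
Product: 25 (1R,2R,4aS,5S)-1-[(3R)-5-(tert-butyldimethylsilyloxy)-3-methylpentyl]-5-(methoxycarbonyl)-2,5-dimethyl-1,2,4a,5,6,7-hexahydronaphthalene-1-carboxylic acid, via silyl ketene acetal 23 (not isolated), via trimethylsilyl ester 24 (not isolated)
Conditions: LiN(i-Pr)2, Me3SiCl–Et3N, THF, −78 °C; then toluene, 90 °C; aq. citric acid, THF
Reagents that add atoms: none
Why: Deprotonation at C9 (the only acidic C–H: tertiary, α to the lactone carbonyl and allylic) in the presence of the silyl chloride gives the O-silylated cyclic dienyl ketene acetal 23, in which C9=C(OSi)–O–C6–C7=C8 is an allyl vinyl ether. On heating, a concerted suprafacial [3,3] sigmatropic shift (Ireland–Claisen rearrangement) forms C8–C9 and breaks O–C6 to give silyl ester 24, hydrolysed to 25 on work-up. The closest known reaction type is the rearrangement of silyl ketene acetals of 6-alkenyl δ-lactones to cyclohexenecarboxylic acids; the new features are only the extra C1=C10 conjugation and the fusion to ring A. Ring B closes by joining the two ends of the tethered allyl vinyl ether in a six-centre transition state; because C9 and C6 are already linked by C10–C5, the ketene acetal carbon and C7 must lie on the same side, so the chair is impossible and the boat is enforced. At C8 the E geometry places the propenyl methyl in the outer position of the boat, which makes it cis to the carboxyl on C9. At C9 the former lactone carbonyl becomes the carboxyl on the face of the C8 methyl and the alkylated chain takes the other position, and since the new bond forms on the face of the lactone from which the propenyl group projects, the 6S carbinol centre is transferred to 8R,9R with H5 trans to the carboxyl and to the C8 methyl. The step needs enolisation at C9 only and O- over C-silylation (secured by the doubly activated C9–H, the absence of α-hydrogens on the C4 ester and trapping in the flask), and it has no competing allowed shift, because C1 of the dienyl system cannot reach C8 in a six-centre array. Heating is limited to what the shift requires because 23 is sensitive to moisture.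

Step 14
Reactants: 25 (1R,2R,4aS,5S)-1-[(3R)-5-(tert-butyldimethylsilyloxy)-3-methylpentyl]-5-(methoxycarbonyl)-2,5-dimethyl-1,2,4a,5,6,7-hexahydronaphthalene-1-carboxylic acid
Product: 26 (1R,2R,4aS,5S)-1-[(3R)-5-(tert-butyldimethylsilyloxy)-3-methylpentyl]-5-(methoxycarbonyl)-2,5-dimethyl-1,2,3,4,4a,5,6,7-octahydronaphthalene-1-carboxylic acid
Conditions: H2 (1 atm), RhCl(PPh3)3 (cat.), benzene–EtOH, rt
Reagents that add atoms: none
Why: Homogeneous hydrogenation with the rhodium chloride phosphine complex reduces the cis-disubstituted C6=C7 alkene and leaves the hindered trisubstituted C1=C10 alkene beside quaternary C9. It removes the doubly allylic C5–H before any basic step and forms no stereocentre.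

Step 15
Reactants: 26 (1R,2R,4aS,5S)-1-[(3R)-5-(tert-butyldimethylsilyloxy)-3-methylpentyl]-5-(methoxycarbonyl)-2,5-dimethyl-1,2,3,4,4a,5,6,7-octahydronaphthalene-1-carboxylic acid
Product: 28 methyl (1S,5R,6R,8aS)-5-[(3R)-5-(tert-butyldimethylsilyloxy)-3-methylpentyl]-5-formyl-1,6-dimethyl-1,2,3,5,6,7,8,8a-octahydronaphthalene-1-carboxylate, via acid chloride 27 (not isolated)
Conditions: Me2C=C(Cl)NMe2, CH2Cl2, 0 °C to rt; then LiAlH(Ot-Bu)3, THF, −78 °C
Reagents that add atoms: none
Why: The α-chloroenamine converts the hindered acid into acid chloride 27 under neutral conditions (no HCl, so the silyl ether is safe), and the bulky alkoxyaluminium hydride reduces an acid chloride to the aldehyde at low temperature without touching the C4 ester. C9 is quaternary, so the aldehyde can neither enolise nor move into conjugation.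

Step 16
Reactants: 28 methyl (1S,5R,6R,8aS)-5-[(3R)-5-(tert-butyldimethylsilyloxy)-3-methylpentyl]-5-formyl-1,6-dimethyl-1,2,3,5,6,7,8,8a-octahydronaphthalene-1-carboxylate
Product: 30 methyl (1S,5S,6R,8aS)-5-[(3R)-5-(tert-butyldimethylsilyloxy)-3-methylpentyl]-1,5,6-trimethyl-1,2,3,5,6,7,8,8a-octahydronaphthalene-1-carboxylate, via N-silyl hydrazone 29 (not isolated)
Conditions: t-BuMe2SiNHNHSiMe2t-Bu, Sc(OTf)3 (cat.), CH2Cl2, rt; then KOt-Bu, t-BuOH, DMSO, 23 °C
Reagents that add atoms: none
Why: Wolff–Kishner reduction in its N-silyl hydrazone form: condensation gives 29, then base-induced desilylation, tautomerisation to the diazene anion and loss of N2 give the methyl group by protonation. The pathway is anionic, so the carbon on C9 never becomes a radical that could add to the neighbouring C1=C10 alkene. Room temperature and added tert-butanol limit attack on the hindered C4 ester and migration of the alkene.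

Step 17
Reactants: 30 methyl (1S,5S,6R,8aS)-5-[(3R)-5-(tert-butyldimethylsilyloxy)-3-methylpentyl]-1,5,6-trimethyl-1,2,3,5,6,7,8,8a-octahydronaphthalene-1-carboxylate
Product: 31 methyl (1S,5S,6R,8aS)-5-[(3R)-5-(tert-butyldimethylsilyloxy)-3-methylpentyl]-1,5,6-trimethyl-3-oxo-1,2,3,5,6,7,8,8a-octahydronaphthalene-1-carboxylate
Conditions: t-BuOOH (70% in water), Rh2(C6H10NO)4 (dirhodium tetracaprolactamate, cat.), 1,2-dichloroethane, 40 °C
Reagents that add atoms: tert-butyl hydroperoxide, CC(C)(C)OO
Why: Allylic C–H oxidation by tert-butylperoxyl radicals generated by the dirhodium carboxamidate: a hydrogen is taken from C2, the only allylic methylene (C9 has none, C5–H is tertiary and shielded by C4), and the allyl radical is trapped at the unhindered C2 end to give the enone after loss of tert-butanol from the mixed peroxide. The regiochemistry parallels the 7-oxidation of 5-ene steroids.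

Step 18
Reactants: 31 methyl (1S,5S,6R,8aS)-5-[(3R)-5-(tert-butyldimethylsilyloxy)-3-methylpentyl]-1,5,6-trimethyl-3-oxo-1,2,3,5,6,7,8,8a-octahydronaphthalene-1-carboxylate
Product: 32 methyl (1S,5S,6R,8aS)-5-[(3R)-5-hydroxy-3-methylpentyl]-1,5,6-trimethyl-3-oxo-1,2,3,5,6,7,8,8a-octahydronaphthalene-1-carboxylate
Conditions: HF·pyridine, THF, 0 °C to rt
Reagents that add atoms: none
Why: Fluoride cleavage of the primary silyl ether under slightly acidic conditions, which neither enolise the enone toward C5 nor touch the ester.

## Compound list

1 | cyclohexane-1,3-dione | O=C1CCCC(=O)C1 | starting material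
2 | 3-oxocyclohex-1-en-1-yl trifluoromethanesulfonate | O=C1CCCC(OS(=O)(=O)C(F)(F)F)=C1 | intermediate
3 | methyl 3-oxocyclohex-1-ene-1-carboxylate | COC(=O)C1=CC(=O)CCC1 | intermediate
4 | (E)-but-2-enal | C/C=C/C=O | starting material
5 | dimethylaluminium enolate of methyl (S)-1-methyl-3-oxocyclohexane-1-carboxylate (C5=C10 enolate) | COC(=O)[C@@]1(C)CCCC(O[Al](C)C)=C1 | intermediate (not isolated)
6 | methyl (1S,2S)-2-[(1S,2E)-1-hydroxybut-2-en-1-yl]-1-methyl-3-oxocyclohexane-1-carboxylate | COC(=O)[C@@]1(C)CCCC(=O)[C@@H]1[C@H](/C=C/C)O | intermediate
7 | methyl (1S,2S)-1-methyl-3-oxo-2-[(1S,2E)-1-(triethylsilyloxy)but-2-en-1-yl]cyclohexane-1-carboxylate | COC(=O)[C@@]1(C)CCCC(=O)[C@@H]1[C@H](/C=C/C)O[Si](CC)(CC)CC | intermediate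
8 | potassium enolate of 7 (C1=C10 enolate) | COC(=O)[C@@]1(C)CCC=C(O[K])[C@@H]1[C@H](/C=C/C)O[Si](CC)(CC)CC | intermediate (not isolated)
9 | methyl (1S,2S)-1-methyl-2-[(1S,2E)-1-(triethylsilyloxy)but-2-en-1-yl]-3-(trifluoromethanesulfonyloxy)cyclohex-3-ene-1-carboxylate | COC(=O)[C@@]1(C)CCC=C(OS(=O)(=O)C(F)(F)F)[C@@H]1[C@H](/C=C/C)O[Si](CC)(CC)CC | intermediate
10 | tert-butyl bromoacetate | CC(C)(C)OC(=O)CBr | starting material
11 | (2-tert-butoxy-2-oxoethyl)zinc bromide | CC(C)(C)OC(=O)C[Zn]Br | intermediate (not isolated)
12 | methyl (1S,2S)-3-(2-tert-butoxy-2-oxoethyl)-1-methyl-2-[(1S,2E)-1-(triethylsilyloxy)but-2-en-1-yl]cyclohex-3-ene-1-carboxylate | COC(=O)[C@@]1(C)CCC=C(CC(=O)OC(C)(C)C)[C@@H]1[C@H](/C=C/C)O[Si](CC)(CC)CC | intermediate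
13 | trimethylsilyl ester corresponding to 12 (tert-butyl replaced by trimethylsilyl) | COC(=O)[C@@]1(C)CCC=C(CC(=O)O[Si](C)(C)C)[C@@H]1[C@H](/C=C/C)O[Si](CC)(CC)CC | intermediate (not isolated)
14 | methyl (1S,2S)-3-(carboxymethyl)-2-[(1S,2E)-1-hydroxybut-2-en-1-yl]-1-methylcyclohex-3-ene-1-carboxylate | COC(=O)[C@@]1(C)CCC=C(CC(=O)O)[C@@H]1[C@H](/C=C/C)O | intermediate (not isolated)
15 | methyl (1S,8S,8aS)-8-methyl-3-oxo-1-[(E)-prop-1-en-1-yl]-3,4,6,7,8,8a-hexahydro-1H-isochromene-8-carboxylate (4S,5S,6S in halimane numbering) | COC(=O)[C@@]1(C)CCC=C2[C@@H]1[C@H](/C=C/C)OC(=O)C2 | intermediate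
16 | (R)-5-methoxy-3-methyl-5-oxopentanoic acid ((R)-monomethyl 3-methylglutarate) | OC(=O)C[C@@H](C)CC(=O)OC | starting material
17 | methyl (R)-5-hydroxy-3-methylpentanoate | OCC[C@@H](C)CC(=O)OC | intermediate
18 | methyl (S)-5-iodo-3-methylpentanoate | ICC[C@@H](C)CC(=O)OC | intermediate
19 | (S)-5-iodo-3-methylpentan-1-ol | ICC[C@@H](C)CCO | intermediate
20 | (S)-tert-butyl[(5-iodo-3-methylpentyl)oxy]dimethylsilane | ICC[C@@H](C)CCO[Si](C)(C)C(C)(C)C | intermediate
21 | lithium dienolate of 15 (C1=C10–C9=C(OLi)–O) | COC(=O)[C@@]1(C)CCC=C2[C@@H]1[C@H](/C=C/C)OC(O[Li])=C2 | intermediate (not isolated)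
22 | methyl (1S,4R,8S,8aS)-4-[(3R)-5-(tert-butyldimethylsilyloxy)-3-methylpentyl]-8-methyl-3-oxo-1-[(E)-prop-1-en-1-yl]-3,4,6,7,8,8a-hexahydro-1H-isochromene-8-carboxylate (4S,5S,6S,9R,13R in halimane numbering) | COC(=O)[C@@]1(C)CCC=C2[C@@H]1[C@H](/C=C/C)OC(=O)[C@@H]2CC[C@@H](C)CCO[Si](C)(C)C(C)(C)C | intermediate
23 | trimethylsilyl dienyl ketene acetal of 22 | COC(=O)[C@@]1(C)CCC=C2[C@@H]1[C@H](/C=C/C)OC(O[Si](C)(C)C)=C2CC[C@@H](C)CCO[Si](C)(C)C(C)(C)C | intermediate (not isolated)
24 | trimethylsilyl ester of 25 | COC(=O)[C@@]1(C)CCC=C2[C@@H]1C=C[C@@H](C)[C@]2(C(=O)O[Si](C)(C)C)CC[C@@H](C)CCO[Si](C)(C)C(C)(C)C | intermediate (not isolated)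
25 | (1R,2R,4aS,5S)-1-[(3R)-5-(tert-butyldimethylsilyloxy)-3-methylpentyl]-5-(methoxycarbonyl)-2,5-dimethyl-1,2,4a,5,6,7-hexahydronaphthalene-1-carboxylic acid (4S,5S,8R,9R,13R in halimane numbering) | COC(=O)[C@@]1(C)CCC=C2[C@@H]1C=C[C@@H](C)[C@]2(C(=O)O)CC[C@@H](C)CCO[Si](C)(C)C(C)(C)C | intermediate
26 | (1R,2R,4aS,5S)-1-[(3R)-5-(tert-butyldimethylsilyloxy)-3-methylpentyl]-5-(methoxycarbonyl)-2,5-dimethyl-1,2,3,4,4a,5,6,7-octahydronaphthalene-1-carboxylic acid | COC(=O)[C@@]1(C)CCC=C2[C@@H]1CC[C@@H](C)[C@]2(C(=O)O)CC[C@@H](C)CCO[Si](C)(C)C(C)(C)C | intermediate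
27 | acid chloride of 26 | COC(=O)[C@@]1(C)CCC=C2[C@@H]1CC[C@@H](C)[C@]2(C(=O)Cl)CC[C@@H](C)CCO[Si](C)(C)C(C)(C)C | intermediate (not isolated)
28 | methyl (1S,5R,6R,8aS)-5-[(3R)-5-(tert-butyldimethylsilyloxy)-3-methylpentyl]-5-formyl-1,6-dimethyl-1,2,3,5,6,7,8,8a-octahydronaphthalene-1-carboxylate | COC(=O)[C@@]1(C)CCC=C2[C@@H]1CC[C@@H](C)[C@]2(C=O)CC[C@@H](C)CCO[Si](C)(C)C(C)(C)C | intermediate
29 | N-(tert-butyldimethylsilyl)hydrazone of 28 | COC(=O)[C@@]1(C)CCC=C2[C@@H]1CC[C@@H](C)[C@]2(/C=N/N[Si](C)(C)C(C)(C)C)CC[C@@H](C)CCO[Si](C)(C)C(C)(C)C | intermediate (not isolated)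
30 | methyl (1S,5S,6R,8aS)-5-[(3R)-5-(tert-butyldimethylsilyloxy)-3-methylpentyl]-1,5,6-trimethyl-1,2,3,5,6,7,8,8a-octahydronaphthalene-1-carboxylate | COC(=O)[C@@]1(C)CCC=C2[C@@H]1CC[C@@H](C)[C@]2(C)CC[C@@H](C)CCO[Si](C)(C)C(C)(C)C | intermediate
31 | methyl (1S,5S,6R,8aS)-5-[(3R)-5-(tert-butyldimethylsilyloxy)-3-methylpentyl]-1,5,6-trimethyl-3-oxo-1,2,3,5,6,7,8,8a-octahydronaphthalene-1-carboxylate | COC(=O)[C@@]1(C)CC(=O)C=C2[C@@H]1CC[C@@H](C)[C@]2(C)CC[C@@H](C)CCO[Si](C)(C)C(C)(C)C | intermediate
32 | methyl (1S,5S,6R,8aS)-5-[(3R)-5-hydroxy-3-methylpentyl]-1,5,6-trimethyl-3-oxo-1,2,3,5,6,7,8,8a-octahydronaphthalene-1-carboxylate (4S,5S,8R,9S,13R in halimane numbering) | COC(=O)[C@@]1(C)CC(=O)C=C2[C@@H]1CC[C@@H](C)[C@]2(C)CC[C@@H](C)CCO | target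

## Step count and least certain steps

Total: 18 steps. Longest linear sequence: 14 steps (steps 1–7 and 12–18). The chain fragment takes 4 steps (8–11) and joins at step 12.

**Step 13 (key step).** The shift must join fully substituted C9 to secondary C8 through a boat, so it needs heat. During that time the ketene acetal may be lost, either by desilylation back to the lactone or because C-silylation at C1 of the dienolate competed with O-silylation. The fallback exchanges the order of alkylation and rearrangement. Setting out from 15, enolisation and silylation give the unsubstituted silyl ketene acetal F1. It should rearrange more easily, since it forms a tertiary and not a quaternary C9, through the same boat to the trimethylsilyl ester F2 and, after hydrolysis, the C9–H acid F3. Two equivalents of LiN(i-Pr)2 then give the dilithium dienediolate F4, which is alkylated by 20 on the face of C9 opposite the adjacent C8 methyl, so the carboxyl stays cis to that methyl. This comes back to the route at 25. In this variant C9 is set by substrate-controlled enolate alkylation and not by the sigmatropic transfer.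

**Step 3.** The process most likely to fail is facial selection at C5: the methyl and the ester on C4 differ little in size, so attack anti to the ester may be only modest. The aluminium enolate may also add slowly, leaving room for retro-aldol equilibration and for methyl transfer from residual Me3Al to the aldehyde. The fallback separates the two events. Setting out from 3, the conjugate addition is run as before and the enolate is silylated (Me3SiOTf) to the isolable trimethylsilyl enol ether F5. MeLi converts F5 into the lithium enolate F6, which is added to 4 at −78 °C with a short contact time under kinetic control through a closed transition state. This comes back to the route at 6, and the diastereomers are separated there or at 7 if needed.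

**Step 16.** The risk is that the basic medium attacks the C4 methyl ester, or moves the C1=C10 alkene toward the tetrasubstituted C5=C10 position; condensation at the neopentyl aldehyde may also be slow. The fallback is neutral desulfurisation. Setting out from 28, ethane-1,2-dithiol with Zn(OTf)2 in CH2Cl2 gives the 1,3-dithiolane F7, and Raney nickel in ethanol removes the sulfur to give the methyl group. This comes back to the route at 30.

**Step 6.** Transmetalation and reductive elimination at the vinylpalladium flanked by the bulky C5 substituent may be slow, so that reduction of the triflate or homocoupling of the zinc reagent takes over. The fallback builds the lactone by olefination. Setting out from 6, O6 is acylated with diethylphosphonoacetic acid (EDC·HCl, DMAP) to the phosphonoacetate F8. An intramolecular Horner–Wadsworth–Emmons reaction (LiCl, i-Pr2NEt, MeCN) closes the conjugated lactone F9 with a C9=C10 alkene. LiN(i-Pr)2 removes a γ-hydrogen from C1 to give the same dienolate 21, which is alkylated by 20 as in step 12, coming back to the route at 22. This path is shorter but is held in reserve: β-elimination of the acyloxy group from the ketone and γ-deprotonation at C5 instead of C1 are both possible.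

**Step 17.** Hydrogen abstraction from the tertiary allylic C5–H would lead to oxidation at the wrong end of the allyl system, and the new enone may be oxidised further at its γ-position. The fallback is a three-step transposition. Setting out from 30, mCPBA with NaHCO3 gives the epoxide F10 (drawn as the α-epoxide; either face serves because C1 and C10 become trigonal again). LiNEt2 removes a C2 hydrogen and opens it to the tertiary allylic alcohol F11 (C10–OH, C1=C2). Pyridinium chlorochromate then effects the oxidative 1,3-transposition (Babler–Dauben oxidation), coming back to the route at 31.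

## Further compounds

F1 | step 13 | trimethylsilyl dienyl ketene acetal of 15 | COC(=O)[C@@]1(C)CCC=C2[C@@H]1[C@H](/C=C/C)OC(O[Si](C)(C)C)=C2
F2 | step 13 | trimethylsilyl ester of F3 | COC(=O)[C@@]1(C)CCC=C2[C@@H]1C=C[C@@H](C)[C@H]2C(=O)O[Si](C)(C)C
F3 | step 13 | (1R,2R,4aS,5S)-5-(methoxycarbonyl)-2,5-dimethyl-1,2,4a,5,6,7-hexahydronaphthalene-1-carboxylic acid (C9–H acid) | COC(=O)[C@@]1(C)CCC=C2[C@@H]1C=C[C@@H](C)[C@H]2C(=O)O
F4 | step 13 | dilithium dienediolate of F3 | COC(=O)[C@@]1(C)CCC=C2[C@@H]1C=C[C@@H](C)C2=C(O[Li])O[Li]
F5 | step 3 | methyl (S)-1-methyl-3-(trimethylsilyloxy)cyclohex-2-ene-1-carboxylate | COC(=O)[C@@]1(C)CCCC(O[Si](C)(C)C)=C1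
F6 | step 3 | lithium enolate of methyl (S)-1-methyl-3-oxocyclohexane-1-carboxylate (C5=C10 enolate) | COC(=O)[C@@]1(C)CCCC(O[Li])=C1
F7 | step 16 | 1,3-dithiolane of 28 | COC(=O)[C@@]1(C)CCC=C2[C@@H]1CC[C@@H](C)[C@]2(C3SCCS3)CC[C@@H](C)CCO[Si](C)(C)C(C)(C)C
F8 | step 6 | diethylphosphonoacetate ester of 6 | COC(=O)[C@@]1(C)CCCC(=O)[C@@H]1[C@H](/C=C/C)OC(=O)CP(=O)(OCC)OCC
F9 | step 6 | conjugated lactone isomer of 15 (C9=C10 alkene) | COC(=O)[C@@]1(C)CCCC=2[C@@H]1[C@H](/C=C/C)OC(=O)C=2
F10 | step 17 | 1,10-epoxide of 30 (α-epoxide) | COC(=O)[C@@]1(C)CC[C@@H]2O[C@]23[C@@H]1CC[C@@H](C)[C@]3(C)CC[C@@H](C)CCO[Si](C)(C)C(C)(C)C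
F11 | step 17 | tertiary allylic alcohol from F10 (C10–OH, C1=C2) | COC(=O)[C@@]1(C)CC=C[C@]2(O)[C@@H]1CC[C@@H](C)[C@]2(C)CC[C@@H](C)CCO[Si](C)(C)C(C)(C)C
A1 | alternative 1 | bicyclic 1(10),11-diene | COC(=O)[C@@]1(C)CCC=C2[C@@H]1CC[C@@H](C)[C@]2(C)/C=C/[C@@H](C)CCO[Si](C)(C)C(C)(C)C
A2 | alternative 1 | C10 enol triflate with the C9=C11 alkene in the chain | COC(=O)[C@@]1(C)CCC=C(OS(=O)(=O)C(F)(F)F)[C@@H]1CC[C@@H](C)/C(C)=C/C[C@@H](C)CCO[Si](C)(C)C(C)(C)C
A3 | alternative 2 | bicyclic acid ester (C4 carboxyl as latent methyl) | COC(=O)[C@@]1(C(=O)O)C[C@H](O[Si](C)(C)C(C)(C)C)C=C2[C@@H]1CC[C@@H](C)[C@]2(C)CC[C@@H](C)CCOCc3ccc(OC)cc3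
A4 | alternative 2 | δ-lactone malonate with the ring B cyclohexenyl group on C1 (C4 configurationally labile) | COC(=O)C1C[C@H](O[Si](C)(C)C(C)(C)C)[C@H](OC1=O)C2=CCC[C@@H](C)[C@]2(C)CC[C@@H](C)CCOCc3ccc(OC)cc3
A5 | alternative 3 | ring A ketone with C4, C5 and the full chain | COC(=O)[C@@]1(C)CCCC(=O)[C@@H]1CC[C@@H](C)/C(C)=C/C[C@@H](C)CCO[Si](C)(C)C(C)(C)C
A6 | alternative 3 | chain iodide with the E-trisubstituted alkene | ICC[C@@H](C)/C(C)=C/C[C@@H](C)CCO[Si](C)(C)C(C)(C)C
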